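## The problem

Barbatolic acid (18) consists of two benzene rings with the same substitution pattern, joined by a single ester bond: in each ring C1 carries a carboxyl carbon, C2 and C4 hydroxyl groups, C3 a formyl group and C5 hydrogen. C6 is a methyl group in ring A and an oxymethylene group in ring B, whose oxygen is acylated by the C1 carboxyl of ring A, while the C1 carboxyl of ring B is free. There is no stereocenter, so the synthesis is a matter of regiochemistry and functional-group tolerance only. The bond between the rings is a benzyl ester that would not survive a late hydrogenolysis, and a free hydroxymethyl group at C6 of ring B next to a C1 ester would close to a phthalide. The two formyl C–H bonds are open to radical abstraction, oxidation and reduction, and 2,4-dihydroxybenzoic acids lose carbon dioxide in hot acid. C1 is the most crowded ring position, flanked by the C2 oxygen and the C6 carbon, and direct carboxylation of a 3,5-dioxygenated toluene reaches it poorly. The enabling feature is the sequence C6 (carbon substituent), C1 (carboxyl), C2 (oxygen) on three neighbouring ring atoms, which is what an aryne with an alkoxy group beside the triple bond delivers when a carbon nucleophile enters at the far aryne carbon and an electrophile is taken up at the near one. Since both rings share this skeleton, one arene synthesis can feed both halves.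

## Retrosynthesis

**18 ⇒ 17 ⇒ 16 (protecting groups only).** No skeletal bond is cut. The last operations are chosen so that the inter-ring benzyl ester survives. The ring B carboxyl is released by acidolysis of the tert-butyl ester 17, which is safe because the benzylic carbon is meta to both hydroxyl groups and cannot ionise. Before that, four acetyl groups are removed from 16 by basic methanolysis, which the hindered 2,6-disubstituted aroyl ester resists. Benzyl or methyl protection at this stage would require hydrogenolysis or boron halides and is therefore excluded.

**16 ⇒ 13 + 15 (benzylic C–O bond).** The bond between the ring A carboxylate oxygen and the ring B methylene carbon is cut. The neighbouring cut, at the acyl C–O bond, would need a ring B benzylic alcohol, which lactonises onto its own C1 ester, and would need activation of a doubly ortho-substituted acid. Alkylation of carboxylic acid 13 with benzylic bromide 15 forms the bond at oxygen, away from the hindrance. The precursors are two monocyclic compounds of the same skeleton. The forward reaction must alkylate the carboxylate and leave the phenols of 13 alone, which KHCO3 as the base should ensure.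

**15 ⇒ 14 ⇒ 12 (C–Br bond at the C6 methyl group).** A radical bromination is the shortest way to activate the methyl group. It requires a ring that is not attacked by electrophilic bromine and a formyl group that does not offer its C–H bond to the bromine atom. Exhaustive acetylation of 12 to tetraacetate 14 answers both: the phenols become acetates and the aldehyde a geminal diacetate. Brominating with the free aldehyde present would be shorter in principle, but aldehydes are converted into acyl bromides under these conditions.

**13 ⇒ 12.** Ring A needs only the free acid, obtained from the same tert-butyl ester 12 by acidolysis.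

**12 ⇒ 11 (C3–CHO bond).** The formyl group is introduced after the arene is complete and before the two halves diverge, so that one formylation serves both rings and a C5 isomer can be removed on a small monomer. The forward reaction must prefer C3 over C5 and must not be acidic enough to cleave the tert-butyl ester, which points to a magnesium phenoxide-directed ortho-formylation.

**11 ⇒ 10 ⇒ 9 (protecting-group exchange).** The benzyl ethers that carry the oxygens through the organometallic step must be removed before the inter-ring ester exists. The acid 9 is first converted into the tert-butyl ester 10, which prevents decarboxylation and stays on ring B to the end; hydrogenolysis then gives 11.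

**9 ⇒ 3 + 4 + 5 (C6–CH3 and C1–CO2H bonds).** Both bonds are cut in one step: aryl triflate 3 is the precursor of 3,5-bis(benzyloxy)benzyne 7, methylmagnesium bromide 4 supplies the methyl group and carbon dioxide 5 the carboxyl carbon. The route passes through the magnesiated triflate 6 and the arylmagnesium 8. The neighbouring options, directed metalation or electrophilic substitution of an arene that already carries the methyl group and both ether oxygens, would functionalise the position between the two oxygens (the future C3) or give mixtures, whereas in 3 the positions of iodine and triflate fix where the two new bonds form. The precursor is a trioxygenated benzene with no carbon substituent. The forward reaction must add methyl at the aryne carbon remote from oxygen.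

**3 ⇒ 2 ⇒ 1.** The O–S and C–I bonds are cut: triflation of iodophenol 2, and ortho-iodination of the purchasable phenol 1.

## Roads not taken

**Alternative 1:** The ring is cut at C1–C6 and C3–C4 and assembled from two acyclic esters. The enolate of tert-butyl acetoacetate A1 adds to ethyl crotonate A2 in a Michael reaction, and the methyl carbon of A1 then closes the ring by Claisen acylation on the ester carbonyl of A2 to give tert-butyl 6-methyl-2,4-dioxocyclohexane-1-carboxylate A3. C3 of A3 is the central carbon of a cyclic 1,3-dione, so formylation to tert-butyl 3-formyl-6-methyl-2,4-dioxocyclohexane-1-carboxylate A4 has no regiochemical choice, and dehydrogenation of A4 would give tert-butyl ester 12 of the present route.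
- Merits: A1 and A2 are commodity esters, one step leads to the carbocycle A3, about three steps lead to 12 instead of six, and there is no C3/C5 question.
- Weak points: the ring of A4 must be aromatised after the formyl group is in place. Halogen- or quinone-based dehydrogenation would act on an enolised aldehyde, an acid-labile tert-butyl β-keto ester and a product resorcinol that halogenates easily.
- Comparison: this road is shorter, cheaper and better at C3. The chosen plan sets against it an arene that is aromatic from the first step, so no oxidation-level change is needed on a formylated, acid-sensitive intermediate.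

**Alternative 2:** Both rings are cut at C1–C2 and C5–C6 while the inter-ring ester is kept. The diyne diester tert-butyl 4-(but-2-ynoyloxy)but-2-ynoate A5 would take up two equivalents of 1-methoxy-1,3-bis(trimethylsilyloxy)buta-1,3-diene A6 at its two triple bonds. Aromatisation by loss of the methoxy group and desilylation would give tert-butyl 2-[(2,4-dihydroxy-6-methylbenzoyl)oxymethyl]-4,6-dihydroxybenzoate A7, to be formylated twice and deprotected.
- Merits: the most convergent plan, perhaps five or six steps. The benzylic ester exists in A5 before either ring, so no benzylic bromination, carboxylate alkylation or aldehyde masking is needed.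
- Weak points: β-substituted ynoates are sluggish dienophiles and need heat, under which the propargylic ester A5 and the ketene acetal A6 are fragile, and two cycloadditions must succeed in one molecule. A7 must then be formylated at C3 of two electronically similar rings, so any C5 attack produces isomers of a late, polar intermediate.
- Comparison: in step count and in avoiding radical chemistry this road is clearly better. The chosen plan sets against it a single formylation on a monomer and an inter-ring ester formed late by a mild substitution.

**Alternative 3:** The ring is cut at C2–C3, C4–C5 and C1–C2. Irradiation of tert-butyl (E)-5-diazo-3-methyl-4-oxopent-2-enoate A8 would give a vinylketene by Wolff rearrangement. [2+2] addition to triisopropyl[(3,3-diethoxyprop-1-yn-1-yl)oxy]silane A9, four-electron opening of the cyclobutenone and six-electron ring closure would give tert-butyl 3-(diethoxymethyl)-2-hydroxy-6-methyl-4-(triisopropylsilyloxy)benzoate A10.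
- Merits: every substituent of A10, the C3 formyl carbon included, is placed by the connectivity of the partners A8 and A9. The two phenols are differentiated and the aldehyde arrives masked.
- Weak points: A8 requires a diazoalkane acylation of a geometrically defined half ester, A9 is a sensitive ynol ether needing several steps, and the annulation is photochemical. The acetal C–H bond of A10 would not tolerate the radical bromination that ring B still needs.
- Comparison: in regiochemical certainty at C3 this road is better than the chosen plan, which relies on a directed formylation. The chosen plan sets against it a purchasable arene, common reagents and no diazo or photochemical step; the step counts are similar once both annulation partners are made.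

Key step: step 3

## Route

Remark: compound 1 is taken to be purchasable; ring positions are numbered as in the target throughout.

Step 1
Reactants: 1 3,5-bis(benzyloxy)phenol
Product: 2 3,5-bis(benzyloxy)-2-iodophenol
Conditions: NIS (1.0 equiv), CH2Cl2, −78 → 0 °C
Reagents that add atoms: N-iodosuccinimide, O=C1CCC(=O)N1I
Why: Electrophilic aromatic iodination; the hydroxyl group is the strongest donor, its two equivalent ortho positions are less hindered than the position between the two benzyloxy groups and are served by hydrogen-bonded delivery of the reagent in a non-polar solvent, and one equivalent at low temperature limits di-iodination.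

Step 2
Reactants: 2 3,5-bis(benzyloxy)-2-iodophenol
Product: 3 3,5-bis(benzyloxy)-2-iodophenyl trifluoromethanesulfonate
Conditions: Tf2O, pyridine, CH2Cl2, 0 °C
Reagents that add atoms: trifluoromethanesulfonic anhydride, O=S(=O)(OS(=O)(=O)C(F)(F)F)C(F)(F)F
Why: O-sulfonylation of a phenol; the pyridine-activated anhydride reacts at oxygen only, giving the ortho-iodoaryl triflate that serves as aryne precursor.

Step 3
Reactants: 3 3,5-bis(benzyloxy)-2-iodophenyl trifluoromethanesulfonate; 4 methylmagnesium bromide; 5 carbon dioxide
Product: 9 2,4-bis(benzyloxy)-6-methylbenzoic acid, via 2-magnesio-3,5-bis(benzyloxy)phenyl triflate 6 (not isolated), via 3,5-bis(benzyloxy)benzyne 7 (not isolated), via 2,4-bis(benzyloxy)-6-methylphenylmagnesium bromide 8 (not isolated)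
Conditions: 4 (4 equiv), THF, −78 °C; iPrMgCl·LiCl (1.05 equiv, slow addition), −78 → −20 °C; 5 (gas), −20 °C → rt; aq. HCl
Reagents that add atoms: none
Why: Iodine–magnesium exchange at the C–I bond, fast at −78 °C because the carbanion is flanked by two oxygen-bearing carbons, gives 6, which expels Mg(OTf)Cl to form aryne 7; the closest known reaction type is the carbomagnesiation of arynes released from 2-magnesioaryl sulfonates followed by an electrophilic quench of the new arylmagnesium. No ring closes and no stereocenter is formed. The step needs regioselectivity across the triple bond: the benzyloxy group beside it distorts the aryne so that the remote carbon (future C6) is the more electrophilic one, and the charge developing at the carbon next to oxygen (future C1) is stabilised inductively and by O–Mg coordination, so methyl should enter at C6 and magnesium should end at C1 in 8; the second benzyloxy group is not adjacent to either aryne carbon and should exert only a small influence. It also needs selectivity among the nucleophiles present: the isopropyl reagent is added slowly as the limiting component and should be consumed by the fast exchange, while 7 is always released into a large excess of 4, which should outcompete 6 and 8 as well. Carbon dioxide is small enough to reach the hindered magnesium-bearing carbon between the benzyloxy and methyl groups, and the excess of 4 is converted only into water-soluble acetate. Acidification liberates 9.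

Step 4
Reactants: 9 2,4-bis(benzyloxy)-6-methylbenzoic acid
Product: 10 tert-butyl 2,4-bis(benzyloxy)-6-methylbenzoate
Conditions: tert-butyl 2,2,2-trichloroacetimidate, BF3·OEt2 (cat.), CH2Cl2/cyclohexane, rt
Reagents that add atoms: tert-butyl 2,2,2-trichloroacetimidate, CC(C)(C)OC(=N)C(Cl)(Cl)Cl
Why: Imidate O-alkylation of a carboxylic acid; the tert-butyl group is transferred to the carboxyl oxygen, so the two ortho substituents that would block acyl substitution do not interfere, and the benzyl ethers tolerate the catalytic Lewis acid.

Step 5
Reactants: 10 tert-butyl 2,4-bis(benzyloxy)-6-methylbenzoate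
Product: 11 tert-butyl 2,4-dihydroxy-6-methylbenzoate
Conditions: H2 (1 atm), Pd/C, EtOAc, rt
Reagents that add atoms: none
Why: Hydrogenolysis of aryl benzyl ethers over Pd/C; the tert-butyl ester is inert, and the benzyl groups are removed here because they could not be removed once the inter-ring benzyl ester exists.

Step 6
Reactants: 11 tert-butyl 2,4-dihydroxy-6-methylbenzoate
Product: 12 tert-butyl 3-formyl-2,4-dihydroxy-6-methylbenzoate
Conditions: MgCl2, Et3N, (CH2O)n, MeCN, reflux; aq. HCl
Reagents that add atoms: formaldehyde (as paraformaldehyde), C=O
Why: Casnati–Skattebøl ortho-formylation; a magnesium phenoxide binds formaldehyde and delivers it to an ortho carbon, and the salicyl alkoxide is oxidised by a second formaldehyde; C3 is ortho to both phenolic oxygens, including the one chelated to magnesium with the ester carbonyl, whereas C5 is ortho to one only and flanked by the methyl group, and the non-acidic medium spares the tert-butyl ester.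

Step 7
Reactants: 12 tert-butyl 3-formyl-2,4-dihydroxy-6-methylbenzoate
Product: 13 3-formyl-2,4-dihydroxy-6-methylbenzoic acid
Conditions: TFA, CH2Cl2, 0 °C → rt
Reagents that add atoms: none
Why: Acidolysis of a tert-butyl ester by alkyl–oxygen cleavage; the formyl group deactivates the ring toward protonation at C1, so decarboxylation should not compete at room temperature.

Step 8
Reactants: 12 tert-butyl 3-formyl-2,4-dihydroxy-6-methylbenzoate
Product: 14 tert-butyl 2,4-diacetoxy-3-(diacetoxymethyl)-6-methylbenzoate
Conditions: Ac2O, Sc(OTf)3 (1 mol %), MeCN, 0 °C → rt
Reagents that add atoms: acetic anhydride, CC(=O)OC(C)=O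
Why: Lewis-acid-catalysed acylation; both phenols are acetylated and the aldehyde, no longer hydrogen-bonded, adds acetic anhydride to give the geminal diacetate (acylal), which deactivates the ring toward ionic bromination and removes the weak formyl C–H bond; a catalytic amount of the triflate at low temperature should leave the tert-butyl ester in place.

Step 9
Reactants: 14 tert-butyl 2,4-diacetoxy-3-(diacetoxymethyl)-6-methylbenzoate
Product: 15 tert-butyl 2,4-diacetoxy-6-(bromomethyl)-3-(diacetoxymethyl)benzoate
Conditions: NBS (1.05 equiv), AIBN (cat.), PhCF3, 80 °C
Reagents that add atoms: N-bromosuccinimide, O=C1CCC(=O)N1Br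
Why: Wohl–Ziegler bromination; the bromine atom abstracts hydrogen from the C6 methyl group, while the only other benzylic hydrogen, at the acylal carbon, is shielded by two ortho and two geminal acetoxy groups and is polarity-mismatched with the electrophilic bromine atom; tert-butyl 2-(bromomethyl)benzoates are accessible in this way.

Step 10
Reactants: 13 3-formyl-2,4-dihydroxy-6-methylbenzoic acid; 15 tert-butyl 2,4-diacetoxy-6-(bromomethyl)-3-(diacetoxymethyl)benzoate
Product: 16 [3,5-diacetoxy-2-(tert-butoxycarbonyl)-4-(diacetoxymethyl)phenyl]methyl 3-formyl-2,4-dihydroxy-6-methylbenzoate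
Conditions: KHCO3 (1.1 equiv), DMF, rt
Reagents that add atoms: none
Why: SN2 O-alkylation of a carboxylate; hydrogen carbonate ionises only the carboxylic acid of 13, not its chelated phenols, and the bond forms at the carboxylate oxygen, away from the ortho substituents; forming the ester from this side avoids a free hydroxymethyl group on ring B, which would close to a phthalide.

Step 11
Reactants: 16 [3,5-diacetoxy-2-(tert-butoxycarbonyl)-4-(diacetoxymethyl)phenyl]methyl 3-formyl-2,4-dihydroxy-6-methylbenzoate
Product: 17 tert-butyl 3-formyl-6-{[(3-formyl-2,4-dihydroxy-6-methylbenzoyl)oxy]methyl}-2,4-dihydroxybenzoate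
Conditions: K2CO3, MeOH/THF, 0 °C; aq. HCl
Reagents that add atoms: none
Why: Base-mediated methanolysis; methoxide removes the two aryl acetates and one acetyl group of the acylal, whose hemiacylal alkoxide then expels acetate to give the aldehyde; the inter-ring ester is a 2,6-disubstituted benzoate with an ionised ortho hydroxyl and should not be attacked, the tert-butyl ester is inert, and the ring B phenoxide oxygens are meta to the benzylic carbon, so no quinone methide elimination can expel the carboxylate.

Step 12
Reactants: 17 tert-butyl 3-formyl-6-{[(3-formyl-2,4-dihydroxy-6-methylbenzoyl)oxy]methyl}-2,4-dihydroxybenzoate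
Product: 18 3-formyl-6-{[(3-formyl-2,4-dihydroxy-6-methylbenzoyl)oxy]methyl}-2,4-dihydroxybenzoic acid (barbatolic acid)
Conditions: TFA, CH2Cl2, 0 °C → rt
Reagents that add atoms: none
Why: Acidolysis of the tert-butyl ester by alkyl–oxygen cleavage; the benzylic ester should not ionise because its carbon is meta to both hydroxyl groups on a ring carrying two acyl substituents, and evaporation should leave 18 without contact with base.

## Compound list

1 | 3,5-bis(benzyloxy)phenol | Oc1cc(OCc2ccccc2)cc(OCc2ccccc2)c1 | starting material
2 | 3,5-bis(benzyloxy)-2-iodophenol | Oc1cc(OCc2ccccc2)cc(OCc2ccccc2)c1I | intermediate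
3 | 3,5-bis(benzyloxy)-2-iodophenyl trifluoromethanesulfonate | FC(F)(F)S(=O)(=O)Oc1cc(OCc2ccccc2)cc(OCc2ccccc2)c1I | intermediate
4 | methylmagnesium bromide | C[Mg]Br | starting material
5 | carbon dioxide | O=C=O | starting material
6 | [2,4-bis(benzyloxy)-6-(trifluoromethylsulfonyloxy)phenyl]magnesium chloride (2-magnesio-3,5-bis(benzyloxy)phenyl triflate) | FC(F)(F)S(=O)(=O)Oc1cc(OCc2ccccc2)cc(OCc2ccccc2)c1[Mg]Cl | intermediate (not isolated)
7 | 3,5-bis(benzyloxy)benzyne | C1#CC(OCc2ccccc2)=CC(OCc2ccccc2)=C1 | intermediate (not isolated)
8 | 2,4-bis(benzyloxy)-6-methylphenylmagnesium bromide | Cc1cc(OCc2ccccc2)cc(OCc2ccccc2)c1[Mg]Br | intermediate (not isolated)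
9 | 2,4-bis(benzyloxy)-6-methylbenzoic acid | Cc1cc(OCc2ccccc2)cc(OCc2ccccc2)c1C(=O)O | intermediate
10 | tert-butyl 2,4-bis(benzyloxy)-6-methylbenzoate | Cc1cc(OCc2ccccc2)cc(OCc2ccccc2)c1C(=O)OC(C)(C)C | intermediate
11 | tert-butyl 2,4-dihydroxy-6-methylbenzoate | Cc1cc(O)cc(O)c1C(=O)OC(C)(C)C | intermediate
12 | tert-butyl 3-formyl-2,4-dihydroxy-6-methylbenzoate | Cc1cc(O)c(C=O)c(O)c1C(=O)OC(C)(C)C | intermediate
13 | 3-formyl-2,4-dihydroxy-6-methylbenzoic acid | Cc1cc(O)c(C=O)c(O)c1C(=O)O | intermediate
14 | tert-butyl 2,4-diacetoxy-3-(diacetoxymethyl)-6-methylbenzoate | Cc1cc(OC(C)=O)c(C(OC(C)=O)OC(C)=O)c(OC(C)=O)c1C(=O)OC(C)(C)C | intermediate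
15 | tert-butyl 2,4-diacetoxy-6-(bromomethyl)-3-(diacetoxymethyl)benzoate | BrCc1cc(OC(C)=O)c(C(OC(C)=O)OC(C)=O)c(OC(C)=O)c1C(=O)OC(C)(C)C | intermediate
16 | [3,5-diacetoxy-2-(tert-butoxycarbonyl)-4-(diacetoxymethyl)phenyl]methyl 3-formyl-2,4-dihydroxy-6-methylbenzoate | Cc1cc(O)c(C=O)c(O)c1C(=O)OCc1cc(OC(C)=O)c(C(OC(C)=O)OC(C)=O)c(OC(C)=O)c1C(=O)OC(C)(C)C | intermediate
17 | tert-butyl 3-formyl-6-{[(3-formyl-2,4-dihydroxy-6-methylbenzoyl)oxy]methyl}-2,4-dihydroxybenzoate | Cc1cc(O)c(C=O)c(O)c1C(=O)OCc1cc(O)c(C=O)c(O)c1C(=O)OC(C)(C)C | intermediate
18 | 3-formyl-6-{[(3-formyl-2,4-dihydroxy-6-methylbenzoyl)oxy]methyl}-2,4-dihydroxybenzoic acid (barbatolic acid) | Cc1cc(O)c(C=O)c(O)c1C(=O)OCc1cc(O)c(C=O)c(O)c1C(=O)O | target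

## Step count and risks

Total: 12 steps. Longest linear sequence: 11 steps (steps 1–6 and 8–12); step 7 branches from 12.

**Step 3 (key step).** The most likely failure is competition for the aryne: addition of the isopropyl reagent or of the arylmagnesium species 6 and 8 in place of methyl, or attack of a Grignard reagent at the triflate sulfur before exchange. Fallback: setting out from 3, the C–I bond would be methoxycarbonylated (CO, MeOH, Et3N, PdCl2(PPh3)2, DMF, 60 °C; with triphenylphosphine ligands the iodide reacts before the triflate) to methyl 2,4-bis(benzyloxy)-6-(trifluoromethylsulfonyloxy)benzoate F1. The triflate would then be exchanged for methyl by Suzuki–Miyaura coupling with trimethylboroxine (Pd(PPh3)4, K2CO3, dioxane, 100 °C) to give methyl 2,4-bis(benzyloxy)-6-methylbenzoate F2, and the hindered ester saponified (KOH, DMSO/H2O, 90 °C) to come back to the route at 9.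

**Step 6.** Poor regioselectivity is the risk: C5 is also ortho to the C4 oxygen, and attack there would give an isomeric aldehyde. Fallback: setting out from 9, hydrogenolysis (H2, Pd/C) would give 2,4-dihydroxy-6-methylbenzoic acid F3, and alkylation of its carboxylate (benzyl bromide, KHCO3, DMF) benzyl 2,4-dihydroxy-6-methylbenzoate F4. Rieche formylation (Cl2CHOMe, TiCl4, CH2Cl2, 0 °C), in which titanium chelated between the C2 and C4 oxygens should direct the electrophile to C3 of the orsellinate ester, would give benzyl 3-formyl-2,4-dihydroxy-6-methylbenzoate F5. Hydrogenolysis of the benzyl ester returns to the route at 13, and part of 13 would be re-esterified with tert-butyl 2,2,2-trichloroacetimidate to reach 12.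

**Step 8.** Loss of the tert-butyl group under the Lewis-acidic acylation, or incomplete acylal formation at the doubly flanked aldehyde, may occur. Fallback: setting out from 13, classical peracetylation (Ac2O, cat. H2SO4, 0 °C, then water to hydrolyse the mixed anhydride) would give 2,4-diacetoxy-3-(diacetoxymethyl)-6-methylbenzoic acid F6. Its esterification with tert-butyl 2,2,2-trichloroacetimidate comes back to the route at 14.

**Step 9.** Hydrogen abstraction at the acylal carbon instead of the methyl group, dibromination, or thermal loss of the tert-butyl group with phthalide closure may occur. Fallback: ring B would be formylated only after the rings are joined. Setting out from 11, acetylation (Ac2O, pyridine) would give tert-butyl 2,4-diacetoxy-6-methylbenzoate F7 and Wohl–Ziegler bromination tert-butyl 2,4-diacetoxy-6-(bromomethyl)benzoate F8. Alkylation of 13 (KHCO3, DMF) would give [3,5-diacetoxy-2-(tert-butoxycarbonyl)phenyl]methyl 3-formyl-2,4-dihydroxy-6-methylbenzoate F9, and methanolysis (K2CO3, MeOH) tert-butyl 2-{[(3-formyl-2,4-dihydroxy-6-methylbenzoyl)oxy]methyl}-4,6-dihydroxybenzoate F10. Magnesium-mediated formylation of the more electron-rich ring B (MgCl2, Et3N, paraformaldehyde) comes back to the route at 17.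

**Step 1.** Iodination at the position between the two benzyloxy groups, or di-iodination, may erode the yield of the ortho isomer. Fallback: setting out from 1, carbamoylation (diethylcarbamoyl chloride, K2CO3, MeCN) would give 3,5-bis(benzyloxy)phenyl N,N-diethylcarbamate F11. Directed ortho-lithiation between the carbamate and a benzyloxy group (LiN(iPr)2, THF, −78 °C) and an iodine quench would give 3,5-bis(benzyloxy)-2-iodophenyl N,N-diethylcarbamate F12, and hydrolysis (NaOH, EtOH, reflux) comes back to the route at 2.

## Further compounds

F1 | step 3 | methyl 2,4-bis(benzyloxy)-6-(trifluoromethylsulfonyloxy)benzoate | COC(=O)c1c(OCc2ccccc2)cc(OCc2ccccc2)cc1OS(=O)(=O)C(F)(F)F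
F2 | step 3 | methyl 2,4-bis(benzyloxy)-6-methylbenzoate | COC(=O)c1c(C)cc(OCc2ccccc2)cc1OCc1ccccc1
F3 | step 6 | 2,4-dihydroxy-6-methylbenzoic acid | Cc1cc(O)cc(O)c1C(=O)O
F4 | step 6 | benzyl 2,4-dihydroxy-6-methylbenzoate | Cc1cc(O)cc(O)c1C(=O)OCc1ccccc1
F5 | step 6 | benzyl 3-formyl-2,4-dihydroxy-6-methylbenzoate | Cc1cc(O)c(C=O)c(O)c1C(=O)OCc1ccccc1
F6 | step 8 | 2,4-diacetoxy-3-(diacetoxymethyl)-6-methylbenzoic acid | Cc1cc(OC(C)=O)c(C(OC(C)=O)OC(C)=O)c(OC(C)=O)c1C(=O)O
F7 | step 9 | tert-butyl 2,4-diacetoxy-6-methylbenzoate | Cc1cc(OC(C)=O)cc(OC(C)=O)c1C(=O)OC(C)(C)C
F8 | step 9 | tert-butyl 2,4-diacetoxy-6-(bromomethyl)benzoate | BrCc1cc(OC(C)=O)cc(OC(C)=O)c1C(=O)OC(C)(C)C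
F9 | step 9 | [3,5-diacetoxy-2-(tert-butoxycarbonyl)phenyl]methyl 3-formyl-2,4-dihydroxy-6-methylbenzoate | Cc1cc(O)c(C=O)c(O)c1C(=O)OCc1cc(OC(C)=O)cc(OC(C)=O)c1C(=O)OC(C)(C)C
F10 | step 9 | tert-butyl 2-{[(3-formyl-2,4-dihydroxy-6-methylbenzoyl)oxy]methyl}-4,6-dihydroxybenzoate | Cc1cc(O)c(C=O)c(O)c1C(=O)OCc1cc(O)cc(O)c1C(=O)OC(C)(C)C
F11 | step 1 | 3,5-bis(benzyloxy)phenyl N,N-diethylcarbamate | CCN(CC)C(=O)Oc1cc(OCc2ccccc2)cc(OCc2ccccc2)c1
F12 | step 1 | 3,5-bis(benzyloxy)-2-iodophenyl N,N-diethylcarbamate | CCN(CC)C(=O)Oc1cc(OCc2ccccc2)cc(OCc2ccccc2)c1I
A1 | alternative 1 | tert-butyl acetoacetate | CC(=O)CC(=O)OC(C)(C)C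
A2 | alternative 1 | ethyl (E)-but-2-enoate (ethyl crotonate) | C/C=C/C(=O)OCC
A3 | alternative 1 | tert-butyl 6-methyl-2,4-dioxocyclohexane-1-carboxylate (mixture of diastereomers and enol tautomers) | CC1CC(=O)CC(=O)C1C(=O)OC(C)(C)C
A4 | alternative 1 | tert-butyl 3-formyl-6-methyl-2,4-dioxocyclohexane-1-carboxylate (mixture of diastereomers and enol tautomers) | CC1CC(=O)C(C=O)C(=O)C1C(=O)OC(C)(C)C
A5 | alternative 2 | tert-butyl 4-(but-2-ynoyloxy)but-2-ynoate | CC#CC(=O)OCC#CC(=O)OC(C)(C)C
A6 | alternative 2 | 1-methoxy-1,3-bis(trimethylsilyloxy)buta-1,3-diene (double-bond geometry not specified) | COC(O[Si](C)(C)C)=CC(=C)O[Si](C)(C)C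
A7 | alternative 2 | tert-butyl 2-[(2,4-dihydroxy-6-methylbenzoyl)oxymethyl]-4,6-dihydroxybenzoate | Cc1cc(O)cc(O)c1C(=O)OCc1cc(O)cc(O)c1C(=O)OC(C)(C)C
A8 | alternative 3 | tert-butyl (E)-5-diazo-3-methyl-4-oxopent-2-enoate | C/C(=C\C(=O)OC(C)(C)C)C(=O)C=[N+]=[N-]
A9 | alternative 3 | triisopropyl[(3,3-diethoxyprop-1-yn-1-yl)oxy]silane | CCOC(OCC)C#CO[Si](C(C)C)(C(C)C)C(C)C
A10 | alternative 3 | tert-butyl 3-(diethoxymethyl)-2-hydroxy-6-methyl-4-(triisopropylsilyloxy)benzoate | CCOC(OCC)c1c(O)c(C(=O)OC(C)(C)C)c(C)cc1O[Si](C(C)C)(C(C)C)C(C)C
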